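**Retrosynthetic overview**
- Target ⇐ acylation of the ring carbinol with the senecioyl group; CH2OH ⇐ methyl ester; oxirane ⇐ hydroxyl-directed epoxidation of the (Z)-trisubstituted ring olefin. The oxirane is the second ring formed.
- 11-membered carbocycle (first ring formed) ⇐ intramolecular, ligand-controlled addition of an (E)-alkenylzinc to a (Z)-enal, which makes the C3–C4 bond, the E-C2=C3 olefin and the C4 stereocentre in one step.
- Alkyne ⇐ aldehyde ⇐ CH2NO2 (Nef, then Ohira–Bestmann); C9=C10 ⇐ E-selective Wittig of a γ-nitro aldehyde with an ester-stabilized ylide.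
- Key disconnection C1–C2: enantioselective conjugate addition of nitromethane (nitronate as formyl-anion equivalent) to citral, which sets the all-carbon quaternary stereocentre.
- Ylide fragment ⇐ methyl 2,5-dibromopentanoate + 2 PPh3 + 1,1-dimethoxyacetone (Z-selective Wittig of a mixed bis-ylide).

Assumption and labels: commercial citral (E/Z mixture) is used and its two iminium isomers are taken to interconvert under the conditions of step 3. Atom labels follow the target SMILES: C1 quaternary carbon, C2=C3 disubstituted olefin, C4 carbinol carbon, C5/C6 oxirane carbons, C9=C10 trisubstituted olefin, C11 ring CH2, C12 CH2OH carbon.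

**Step 1**
Reactants: 1 methyl 2,5-dibromopentanoate (racemic); 2 triphenylphosphine
Product: 3 (5-methoxy-5-oxopentane-1,4-diyl)bis(triphenylphosphonium) dibromide
Conditions: PPh3 (2.2 equiv in all), MeCN, reflux, 48 h
Reagents that add atoms: triphenylphosphine (the second equivalent of 2), c1ccc(cc1)P(c1ccccc1)c1ccccc1
Why: Double SN2 quaternization (phosphonium salt formation) consumes two equivalents of PPh3, one at the primary bromide and one at the α-ester bromide; the stereocentre of racemic 1 is erased when the ylide is formed in step 2.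

**Step 2**
Reactants: 3 the bis-phosphonium dibromide; 4 1,1-dimethoxypropan-2-one
Product: 6 methyl (5Z)-7,7-dimethoxy-6-methyl-2-(triphenyl-λ5-phosphanylidene)hept-5-enoate, via bis-ylide 5 (not isolated)
Conditions: NaHMDS (2.05 equiv), THF, −78→0 °C; then 4, −78 °C→rt
Reagents that add atoms: none
Why: Still-type Z-selective Wittig reaction: only the non-stabilized ylide attacks the α,α-dialkoxy ketone, placing the acetal carbon (C4) cis to the chain (C7), while the ester-stabilized ylide is inert to ketones and survives.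

**Step 3**
Reactants: 7 citral (3,7-dimethylocta-2,6-dienal, E/Z mixture); 8 nitromethane
Product: 9 (3S)-3,7-dimethyl-3-(nitromethyl)oct-6-enal
Conditions: (R)-2-[diphenyl(trimethylsilyloxy)methyl]pyrrolidine (10 mol%), PhCO2H (20 mol%), MeNO2 (10 equiv), MeOH, rt, 3–5 d
Reagents that add atoms: none
Why: Iminium-catalysed asymmetric Michael addition (Hayashi–Jørgensen catalyst) of the nitronate, a formyl-anion equivalent, joins the future aldehyde carbon C2 to the electrophilic β-carbon C1; the CPh2OTMS group shields one face of the (E)-iminium ion (E/Z isomers equilibrate via the dienamine), so the (R)-catalyst gives the (S) quaternary centre.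

**Step 4**
Reactants: 9 the γ-nitro aldehyde; 6 the ylide acetal
Product: 10 methyl (2E,5Z)-2-[(3S)-3,7-dimethyl-3-(nitromethyl)oct-6-en-1-ylidene]-7,7-dimethoxy-6-methylhept-5-enoate
Conditions: toluene, 70 °C, 16 h
Reagents that add atoms: none
Why: Wittig olefination with an α-alkyl ester-stabilized ylide is E-selective (ester trans to C11, so C8 cis to C11 as in the target), and the ylide is too weakly basic to deprotonate the free nitroalkane.

**Step 5**
Reactants: 10 the nitro ester
Product: 12 methyl (2E,5Z)-2-[(3S)-3-formyl-3,7-dimethyloct-6-en-1-ylidene]-7,7-dimethoxy-6-methylhept-5-enoate, via sodium nitronate 11 (not isolated)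
Conditions: NaOMe, MeOH, 0 °C; then aq TiCl3, NH4OAc buffer (pH 5–6), THF/H2O, 0 °C→rt
Reagents that add atoms: water, O
Why: McMurry Ti(III) Nef reaction reduces the nitronate to the imine, which hydrolyses at near-neutral pH to the non-enolizable α-quaternary aldehyde while the acetal, ester and olefins are untouched.

**Step 6**
Reactants: 12 the aldehyde; 13 dimethyl (1-diazo-2-oxopropyl)phosphonate
Product: 14 methyl (2E,5Z)-2-[(3S)-3-ethynyl-3,7-dimethyloct-6-en-1-ylidene]-7,7-dimethoxy-6-methylhept-5-enoate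
Conditions: K2CO3, MeOH, 0 °C→rt
Reagents that add atoms: none
Why: Seyferth–Gilbert homologation (Ohira–Bestmann modification) converts the non-enolizable aldehyde into the terminal alkyne (C2≡C3) under mild base that the methyl ester and acetal tolerate.

**Step 7**
Reactants: 14 the alkyne acetal
Product: 15 methyl (2E,5Z)-2-[(3S)-3-ethynyl-3,7-dimethyloct-6-en-1-ylidene]-6-methyl-7-oxohept-5-enoate
Conditions: 10% aq oxalic acid on SiO2, CH2Cl2, 0 °C→rt, dark
Reagents that add atoms: water, O
Why: Mild heterogeneous acetal hydrolysis frees the (Z)-α-methyl enal (C4) under conditions chosen to avoid Z→E isomerization.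

**Step 8**
Reactants: 15 the alkynyl enal
Product: 18 methyl (1E,4S,5E,7S,8Z)-7-hydroxy-4,8-dimethyl-4-(4-methylpent-3-en-1-yl)cycloundeca-1,5,8-triene-1-carboxylate, via alkenyl(dicyclohexyl)borane 16 (not isolated), via alkenyl(ethyl)zinc 17 (not isolated)
Conditions: Cy2BH (1.05 equiv), toluene, 0 °C; then syringe-pump addition to Et2Zn (1.5 equiv), (−)-MIB (10 mol%), toluene, 0 °C, 2 mM; aq NH4Cl
Reagents that add atoms: none
Why: Oppolzer–Radinov macrocyclization: syn-hydroboration gives the (E)-alkenylborane, B→Zn exchange the alkenylzinc, and amino-alcohol-catalysed 1,2-addition to the enal closes the ring, (−)-MIB directing Si-face attack (as in Et2Zn + PhCHO → S) to give the (S)-C4 carbinol.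

**Step 9**
Reactants: 18 the macrocyclic bis-allylic alcohol
Product: 19 methyl (1S,2S,3E,5S,7E,11R)-2-hydroxy-1,5-dimethyl-5-(4-methylpent-3-en-1-yl)-12-oxabicyclo[9.1.0]dodeca-3,7-diene-8-carboxylate
Conditions: VO(acac)2 (5 mol%), TBHP (1.5 equiv, decane), CH2Cl2, 0 °C→rt
Reagents that add atoms: tert-butyl hydroperoxide, CC(C)(C)OO
Why: Hydroxyl-directed vanadium-catalysed epoxidation reacts fastest at the more nucleophilic trisubstituted allylic olefin (the enoate and the homoprenyl olefin are not directed), and the cis-cycloalkenol/A(1,2)-strain transition state delivers oxygen syn to the carbinol oxygen (erythro), setting C5 and C6.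

**Step 10**
Reactants: 19 the epoxy alcohol ester
Product: 20 (1S,2S,3E,5S,7E,11R)-8-(hydroxymethyl)-1,5-dimethyl-5-(4-methylpent-3-en-1-yl)-12-oxabicyclo[9.1.0]dodeca-3,7-dien-2-ol
Conditions: DIBAL (3.5 equiv), CH2Cl2, −78 °C; Rochelle salt
Reagents that add atoms: none
Why: DIBAL 1,2-reduction of the α,β-unsaturated methyl ester gives the primary allylic alcohol at −78 °C, where the epoxide and olefins are inert and no stereocentre is touched.

**Step 11**
Reactants: 20 the epoxy diol; 21 3-methylbut-2-enoyl chloride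
Product: 24 [(1R,2S,3E,5S,7E,11R)-8-(hydroxymethyl)-1,5-dimethyl-5-(4-methylpent-3-en-1-yl)-12-oxabicyclo[9.1.0]dodeca-3,7-dien-2-yl] 3-methylbut-2-enoate (CNP0318149.1), via primary TES ether 22 (not isolated), via TES ether senecioate 23 (not isolated)
Conditions: TESCl (1.05 equiv), pyridine, CH2Cl2, −40 °C; then 21 (3 equiv), DMAP, 0 °C→rt; then TBAF/AcOH (1:1), THF, 0 °C
Reagents that add atoms: chlorotriethylsilane, CC[Si](Cl)(CC)CC (its silyl group is carried only in 22 and 23 and is absent from 24)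
Why: Transient-protection acylation: the primary allylic OH is silylated selectively over the hindered secondary OH, DMAP-catalysed esterification (pyridine as base to limit deconjugation of the acyl group) installs the senecioate, and acetic acid-buffered fluoride removes the TES group without Payne rearrangement, acyl migration or epoxide opening.

**Compound list**
1 | methyl 2,5-dibromopentanoate (racemic) | COC(=O)C(Br)CCCBr | starting material
2 | triphenylphosphine | c1ccc(cc1)P(c1ccccc1)c1ccccc1 | starting material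
3 | (5-methoxy-5-oxopentane-1,4-diyl)bis(triphenylphosphonium) dibromide | COC(=O)C(CCC[P+](c1ccccc1)(c1ccccc1)c1ccccc1)[P+](c1ccccc1)(c1ccccc1)c1ccccc1.[Br-].[Br-] | intermediate
4 | 1,1-dimethoxypropan-2-one | CC(=O)C(OC)OC | starting material
5 | methyl 2,5-bis(triphenyl-λ5-phosphanylidene)pentanoate | COC(=O)C(CCC=P(c1ccccc1)(c1ccccc1)c1ccccc1)=P(c1ccccc1)(c1ccccc1)c1ccccc1 | intermediate (not isolated)
6 | methyl (5Z)-7,7-dimethoxy-6-methyl-2-(triphenyl-λ5-phosphanylidene)hept-5-enoate | COC(=O)C(CC/C=C(C)\C(OC)OC)=P(c1ccccc1)(c1ccccc1)c1ccccc1 | intermediate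
7 | citral (3,7-dimethylocta-2,6-dienal, E/Z mixture) | CC(C)=CCCC(C)=CC=O | starting material
8 | nitromethane | C[N+](=O)[O-] | starting material
9 | (3S)-3,7-dimethyl-3-(nitromethyl)oct-6-enal | CC(C)=CCC[C@](CC=O)(C)C[N+](=O)[O-] | intermediate
10 | methyl (2E,5Z)-2-[(3S)-3,7-dimethyl-3-(nitromethyl)oct-6-en-1-ylidene]-7,7-dimethoxy-6-methylhept-5-enoate | CC(C)=CCC[C@](C/C=C(\CC/C=C(C)\C(OC)OC)C(=O)OC)(C)C[N+](=O)[O-] | intermediate
11 | sodium aci-nitronate of 10 (C=NO2 Na at the former CH2NO2 carbon) | CC(C)=CCC[C@](C/C=C(\CC/C=C(C)\C(OC)OC)C(=O)OC)(C)C=[N+]([O-])[O-].[Na+] | intermediate (not isolated)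
12 | methyl (2E,5Z)-2-[(3S)-3-formyl-3,7-dimethyloct-6-en-1-ylidene]-7,7-dimethoxy-6-methylhept-5-enoate | CC(C)=CCC[C@](C/C=C(\CC/C=C(C)\C(OC)OC)C(=O)OC)(C)C=O | intermediate
13 | dimethyl (1-diazo-2-oxopropyl)phosphonate | CC(=O)C(=[N+]=[N-])P(=O)(OC)OC | starting material
14 | methyl (2E,5Z)-2-[(3S)-3-ethynyl-3,7-dimethyloct-6-en-1-ylidene]-7,7-dimethoxy-6-methylhept-5-enoate | CC(C)=CCC[C@](C/C=C(\CC/C=C(C)\C(OC)OC)C(=O)OC)(C)C#C | intermediate
15 | methyl (2E,5Z)-2-[(3S)-3-ethynyl-3,7-dimethyloct-6-en-1-ylidene]-6-methyl-7-oxohept-5-enoate | CC(C)=CCC[C@](C/C=C(\CC/C=C(C)\C=O)C(=O)OC)(C)C#C | intermediate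
16 | methyl (2E,5Z)-2-{(3S)-3-[(E)-2-(dicyclohexylboranyl)ethenyl]-3,7-dimethyloct-6-en-1-ylidene}-6-methyl-7-oxohept-5-enoate | CC(C)=CCC[C@](C/C=C(\CC/C=C(C)\C=O)C(=O)OC)(C)/C=C/B(C1CCCCC1)C1CCCCC1 | intermediate (not isolated)
17 | methyl (2E,5Z)-2-{(3S)-3-[(E)-2-(ethylzincio)ethenyl]-3,7-dimethyloct-6-en-1-ylidene}-6-methyl-7-oxohept-5-enoate | CC(C)=CCC[C@](C/C=C(\CC/C=C(C)\C=O)C(=O)OC)(C)/C=C/[Zn]CC | intermediate (not isolated)
18 | methyl (1E,4S,5E,7S,8Z)-7-hydroxy-4,8-dimethyl-4-(4-methylpent-3-en-1-yl)cycloundeca-1,5,8-triene-1-carboxylate | CC(C)=CCC[C@]1(C)/C=C/[C@H](O)/C(C)=C\CC/C(C(=O)OC)=C\C1 | intermediate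
19 | methyl (1S,2S,3E,5S,7E,11R)-2-hydroxy-1,5-dimethyl-5-(4-methylpent-3-en-1-yl)-12-oxabicyclo[9.1.0]dodeca-3,7-diene-8-carboxylate | CC(C)=CCC[C@]1(C)/C=C/[C@H](O)[C@]2(C)O[C@@H]2CC/C(C(=O)OC)=C\C1 | intermediate
20 | (1S,2S,3E,5S,7E,11R)-8-(hydroxymethyl)-1,5-dimethyl-5-(4-methylpent-3-en-1-yl)-12-oxabicyclo[9.1.0]dodeca-3,7-dien-2-ol | CC(C)=CCC[C@]1(C)/C=C/[C@H](O)[C@]2(C)O[C@@H]2CC/C(CO)=C\C1 | intermediate
21 | 3-methylbut-2-enoyl chloride | CC(C)=CC(Cl)=O | starting material
22 | (1S,2S,3E,5S,7E,11R)-1,5-dimethyl-5-(4-methylpent-3-en-1-yl)-8-{[(triethylsilyl)oxy]methyl}-12-oxabicyclo[9.1.0]dodeca-3,7-dien-2-ol | CC(C)=CCC[C@]1(C)/C=C/[C@H](O)[C@]2(C)O[C@@H]2CC/C(CO[Si](CC)(CC)CC)=C\C1 | intermediate (not isolated)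
23 | [(1R,2S,3E,5S,7E,11R)-1,5-dimethyl-5-(4-methylpent-3-en-1-yl)-8-{[(triethylsilyl)oxy]methyl}-12-oxabicyclo[9.1.0]dodeca-3,7-dien-2-yl] 3-methylbut-2-enoate | CC(C)=CCC[C@]1(C)/C=C/[C@H](OC(=O)C=C(C)C)[C@]2(C)O[C@@H]2CC/C(CO[Si](CC)(CC)CC)=C\C1 | intermediate (not isolated)
24 | [(1R,2S,3E,5S,7E,11R)-8-(hydroxymethyl)-1,5-dimethyl-5-(4-methylpent-3-en-1-yl)-12-oxabicyclo[9.1.0]dodeca-3,7-dien-2-yl] 3-methylbut-2-enoate | CC(C)=CCC[C@]1(C)/C=C/[C@H](OC(=O)C=C(C)C)[C@]2(C)O[C@@H]2CC/C(CO)=C\C1 | target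

**Step count and risks**
Total step count: 11. Longest linear sequence: 10 steps (steps 1, 2, 4–11, from methyl 2,5-dibromopentanoate); 9 steps from citral.

Most likely to fail, first: step 3. β,β-Dialkyl enals are slow iminium acceptors, and geranial and neral lead to opposite enantiomers, so the ee depends on fast E/Z equilibration. The fallback sets out from nitromethane 8, which is condensed with commercial 6-methylhept-5-en-2-one (Henry reaction and dehydration, NH4OAc/AcOH, E isomer separated) to give (E)-2,6-dimethyl-1-nitrohepta-1,5-diene F1. An enamine-catalysed conjugate addition of acetaldehyde to this β,β-disubstituted nitroalkene (Wennemers-type tripeptide or a diarylprolinol silyl ether, enantiomer chosen for the S centre) then forms the C1–C11 bond instead of C1–C2 and comes back to the route at 9.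

Second: step 8. The precedent for this macrocyclization is a 15-membered ring; an 11-membered ring may close poorly or give ethyl transfer or aldehyde reduction. The fallback sets out from alkyne acetal 14. Hydrozirconation (Cp2Zr(H)Cl) and iodinolysis give the (E)-vinyl iodide acetal F2, and acetal hydrolysis as in step 7 gives the iodo enal F3. Nozaki–Hiyama–Kishi macrocyclization (CrCl2, cat. NiCl2, DMSO/THF, high dilution) gives the epimeric ring carbinol mixture F4. Dess–Martin oxidation gives the cross-conjugated dienone F5, and (R)-CBS/catecholborane reduction (the α-methyl alkenyl group acting as the large substituent) returns to the route at 18.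

Third: step 9. The cis ring substituent at C6 exerts A(1,3) strain that could erode or reverse the erythro preference, and the C2=C3 olefin is also allylic to the hydroxyl. The fallback sets out from enal 15 and installs the oxirane before ring closure. Luche reduction gives the (Z)-allylic alcohol F6, Sharpless asymmetric epoxidation with Ti(OiPr)4/L-(+)-DET/TBHP gives the epoxy alcohol F7 under reagent control, and Dess–Martin oxidation gives the epoxy aldehyde F8. The alkenylzinc macrocyclization of step 8 is then run on this aldehyde (ligand control and Felkin preference both favouring the erythro carbinol) and comes back to the route at 19.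

**Further compounds**
F1 | step 3 | (E)-2,6-dimethyl-1-nitrohepta-1,5-diene | CC(C)=CCC/C(C)=C/[N+](=O)[O-]
F2 | step 8 | methyl (2E,5Z)-2-{(3S)-3-[(E)-2-iodoethenyl]-3,7-dimethyloct-6-en-1-ylidene}-7,7-dimethoxy-6-methylhept-5-enoate | CC(C)=CCC[C@](C/C=C(\CC/C=C(C)\C(OC)OC)C(=O)OC)(C)/C=C/I
F3 | step 8 | methyl (2E,5Z)-2-{(3S)-3-[(E)-2-iodoethenyl]-3,7-dimethyloct-6-en-1-ylidene}-6-methyl-7-oxohept-5-enoate | CC(C)=CCC[C@](C/C=C(\CC/C=C(C)\C=O)C(=O)OC)(C)/C=C/I
F4 | step 8 | methyl (1E,4S,5E,7RS,8Z)-7-hydroxy-4,8-dimethyl-4-(4-methylpent-3-en-1-yl)cycloundeca-1,5,8-triene-1-carboxylate (carbinol epimer mixture) | CC(C)=CCC[C@]1(C)/C=C/C(O)/C(C)=C\CC/C(C(=O)OC)=C\C1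
F5 | step 8 | methyl (1E,4S,5E,8Z)-4,8-dimethyl-4-(4-methylpent-3-en-1-yl)-7-oxocycloundeca-1,5,8-triene-1-carboxylate | CC(C)=CCC[C@]1(C)/C=C/C(=O)/C(C)=C\CC/C(C(=O)OC)=C\C1
F6 | step 9 | methyl (2E,5Z)-2-[(3S)-3-ethynyl-3,7-dimethyloct-6-en-1-ylidene]-7-hydroxy-6-methylhept-5-enoate | CC(C)=CCC[C@](C/C=C(\CC/C=C(C)\CO)C(=O)OC)(C)C#C
F7 | step 9 | methyl (2E)-2-[(3S)-3-ethynyl-3,7-dimethyloct-6-en-1-ylidene]-4-[(2R,3S)-3-(hydroxymethyl)-3-methyloxiran-2-yl]butanoate | CC(C)=CCC[C@](C/C=C(\CC[C@H]1O[C@@]1(C)CO)C(=O)OC)(C)C#C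
F8 | step 9 | methyl (2E)-2-[(3S)-3-ethynyl-3,7-dimethyloct-6-en-1-ylidene]-4-[(2R,3R)-3-formyl-3-methyloxiran-2-yl]butanoate | CC(C)=CCC[C@](C/C=C(\CC[C@H]1O[C@@]1(C)C=O)C(=O)OC)(C)C#C
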